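The route disconnects the O1–C5 bond of the tetrahydrofuran (O1; C2 aryl; C3 CH2OH; C4 OH; C5 benzyl). That ring carries its ring oxygen on C5 and a free hydroxyl on the neighbouring C4, cis to the C5 benzyl group, which is the imprint of a cis-4,5-epoxide opened at C5 by the C2 hydroxyl. One acid-promoted 5-endo cyclisation therefore closes the tetrahydrofuran, forms O1–C5 with inversion and releases the C4 hydroxyl. Its precursor is an anti-configured 2-hydroxy cis-4,5-epoxide with a silyl-protected CH2OH on C3, attached to a preformed cis-dihydrobenzofuran; its four contiguous centres all descend from one propargylic mesylate.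

Key step: step 21

Remark: as written, the dihydrobenzofuran of the target is 2,3-cis, (2R,3R); the route builds that relation and avoids conditions that would epimerise it.
Remark: Rh2(S-PTTL)4 is assumed to give the (2R,3S) cis ester, as it does with simpler aryldiazoacetates; if the sense is opposite, the enantiomeric catalyst is used.
Remark: 4-(benzyloxy)-3-methoxybenzyl alcohol is taken as a purchased material (it is O-benzylated, reduced vanillin).
Remark: both primary alcohols carry tert-butyldiphenylsilyl groups, so that only the triethylsilyl ether answers to buffered HF and nothing is lost under the acid of the key step.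
Abbreviations: ArV = 4-(benzyloxy)-3-methoxyphenyl; DHB = (2R,3R)-2-ArV-3-[(tert-butyldiphenylsilyloxy)methyl]-7-methoxy-2,3-dihydro-1-benzofuran-5-yl (2,3-cis); the locants C2–C5 of the tetrahydrofuran are also used for the open-chain intermediates.

Step 1
Reactants: 1 (2-hydroxy-3-methoxyphenyl)acetic acid
Product: 2 methyl (2-hydroxy-3-methoxyphenyl)acetate
Conditions: MeOH, H2SO4 (cat.), reflux
Reagents that add atoms: methanol, CO
Why: Fischer esterification in excess methanol drives the acid (or any lactone formed from it) to the methyl ester.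

Step 2
Reactants: 2 methyl (2-hydroxy-3-methoxyphenyl)acetate
Product: 3 methyl (5-bromo-2-hydroxy-3-methoxyphenyl)acetate
Conditions: NBS, MeCN, 0 °C
Reagents that add atoms: N-bromosuccinimide, O=C1CCC(=O)N1Br
Why: Electrophilic aromatic bromination goes para to the free phenol because both ortho positions are substituted, which installs the handle for the later formyl group.

Step 3
Reactants: 4 4-(benzyloxy)-3-methoxybenzyl alcohol
Product: 5 4-(benzyloxy)-3-methoxybenzyl bromide
Conditions: PBr3, Et2O, 0 °C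
Reagents that add atoms: phosphorus tribromide, BrP(Br)Br
Why: Conversion of a primary benzylic alcohol into the bromide with PBr3 (substitution of the intermediate phosphite) is routine and leaves the aryl ethers untouched.

Step 4
Reactants: 3 methyl (5-bromo-2-hydroxy-3-methoxyphenyl)acetate; 5 4-(benzyloxy)-3-methoxybenzyl bromide
Product: 6 methyl {2-[(4-benzyloxy-3-methoxybenzyl)oxy]-5-bromo-3-methoxyphenyl}acetate
Conditions: K2CO3, DMF, rt
Reagents that add atoms: none
Why: Williamson etherification of the phenoxide with the reactive benzylic bromide; carbonate is too weak to enolise the arylacetate.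

Step 5
Reactants: 6 methyl {2-[(4-benzyloxy-3-methoxybenzyl)oxy]-5-bromo-3-methoxyphenyl}acetate
Product: 7 methyl 2-diazo-2-{2-[(4-benzyloxy-3-methoxybenzyl)oxy]-5-bromo-3-methoxyphenyl}acetate
Conditions: p-ABSA, DBU, MeCN, 0 °C to rt
Reagents that add atoms: 4-acetamidobenzenesulfonyl azide, CC(=O)Nc1ccc(cc1)S(=O)(=O)N=[N+]=[N-]
Why: Regitz diazo transfer to the arylacetate enolate is the standard entry to donor/acceptor aryldiazoacetates.

Step 6
Reactants: 7 methyl 2-diazo-2-{2-[(4-benzyloxy-3-methoxybenzyl)oxy]-5-bromo-3-methoxyphenyl}acetate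
Product: 8 methyl (2R,3S)-2-ArV-5-bromo-7-methoxy-2,3-dihydro-1-benzofuran-3-carboxylate (2,3-cis)
Conditions: Rh2(S-PTTL)4 (1 mol %), toluene, −60 °C
Reagents that add atoms: none
Why: Intramolecular 1,5 C–H insertion of the rhodium carbenoid into the ether-activated benzylic C–H closes the dihydrofuran; the chiral carboxylate catalyst sets C2 (R) and the kinetic insertion geometry gives the 2,3-cis ester (C3 S).

Step 7
Reactants: 8 methyl (2R,3S)-2-ArV-5-bromo-7-methoxy-2,3-dihydro-1-benzofuran-3-carboxylate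
Product: 9 [(2R,3R)-2-ArV-5-bromo-7-methoxy-2,3-dihydro-1-benzofuran-3-yl]methanol (2,3-cis)
Conditions: i-Bu2AlH (DIBAL-H), CH2Cl2, −78 °C; Rochelle salt work-up
Reagents that add atoms: none
Why: Hydride reduction of the ester at low temperature outruns enolisation, so the cis relation is kept (the descriptor at C3 changes by priority only) and the aryl bromide is untouched.

Step 8
Reactants: 9 [(2R,3R)-2-ArV-5-bromo-7-methoxy-2,3-dihydro-1-benzofuran-3-yl]methanol
Product: 10 (2R,3R)-2-ArV-5-bromo-3-[(tert-butyldiphenylsilyloxy)methyl]-7-methoxy-2,3-dihydro-1-benzofuran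
Conditions: TBDPSCl, imidazole, DMF, rt
Reagents that add atoms: tert-butyl(chloro)diphenylsilane, CC(C)(C)[Si](Cl)(c1ccccc1)c1ccccc1
Why: Silylation of the primary alcohol gives an ether that survives organolithiums, mild acid and buffered HF.

Step 9
Reactants: 10 (2R,3R)-2-ArV-5-bromo-3-[(tert-butyldiphenylsilyloxy)methyl]-7-methoxy-2,3-dihydro-1-benzofuran
Product: 12 (2R,3R)-2-ArV-3-[(tert-butyldiphenylsilyloxy)methyl]-7-methoxy-2,3-dihydro-1-benzofuran-5-carbaldehyde, via aryllithium 11 (not isolated)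
Conditions: n-BuLi, THF, −78 °C; then DMF, −78 to 0 °C; aq NH4Cl
Reagents that add atoms: N,N-dimethylformamide, CN(C)C=O
Why: Bromine–lithium exchange at −78 °C is faster than any deprotonation, and formylation of the aryllithium with DMF (Bouveault aldehyde synthesis) does not touch the two stereocentres.

Step 10
Reactants: 13 (tert-butyldiphenylsilyloxy)acetaldehyde; 14 ethynyltrimethylsilane
Product: 16 rac-1-(tert-butyldiphenylsilyloxy)-4-(trimethylsilyl)but-3-yn-2-ol, via lithium trimethylsilylacetylide 15 (not isolated)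
Conditions: 14, n-BuLi, THF, −78 °C; then 13, −78 °C; aq NH4Cl
Reagents that add atoms: none
Why: 1,2-Addition of a lithium acetylide to an aldehyde; the racemic alcohol is only a stepping stone to the ketone.

Step 11
Reactants: 16 rac-1-(tert-butyldiphenylsilyloxy)-4-(trimethylsilyl)but-3-yn-2-ol
Product: 17 1-(tert-butyldiphenylsilyloxy)-4-(trimethylsilyl)but-3-yn-2-one
Conditions: Dess–Martin periodinane, CH2Cl2, rt
Reagents that add atoms: none
Why: Dess–Martin oxidation of a propargylic alcohol to the ynone is mild and leaves both silyl groups in place.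

Step 12
Reactants: 17 1-(tert-butyldiphenylsilyloxy)-4-(trimethylsilyl)but-3-yn-2-one
Product: 18 (S)-1-(tert-butyldiphenylsilyloxy)-4-(trimethylsilyl)but-3-yn-2-ol
Conditions: RuCl[(R,R)-TsDPEN](p-cymene) (1 mol %), i-PrOH, rt
Reagents that add atoms: none
Why: Noyori asymmetric transfer hydrogenation of an alkynyl ketone, in which the alkyne takes the role of the aryl group, so the (R,R) catalyst delivers hydride to the face that gives the (S) carbinol (the descriptor is reversed against the methyl ketone series because CH2OSi outranks the alkyne).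

Step 13
Reactants: 18 (S)-1-(tert-butyldiphenylsilyloxy)-4-(trimethylsilyl)but-3-yn-2-ol
Product: 19 (S)-1-(tert-butyldiphenylsilyloxy)but-3-yn-2-ol
Conditions: K2CO3 (cat.), MeOH, 0 °C to rt
Reagents that add atoms: none
Why: Base-catalysed protodesilylation cleaves only the alkynyl C–Si bond; the silyl ether and the carbinol centre are unaffected.

Step 14
Reactants: 19 (S)-1-(tert-butyldiphenylsilyloxy)but-3-yn-2-ol
Product: 20 (S)-1-(tert-butyldiphenylsilyloxy)but-3-yn-2-yl methanesulfonate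
Conditions: MsCl, Et3N, CH2Cl2, −78 to 0 °C
Reagents that add atoms: methanesulfonyl chloride, CS(=O)(=O)Cl
Why: O-Sulfonylation proceeds with retention at carbon and supplies the leaving group for the palladium step.

Step 15
Reactants: 20 (S)-1-(tert-butyldiphenylsilyloxy)but-3-yn-2-yl methanesulfonate; 12 (2R,3R)-2-ArV-3-[(tert-butyldiphenylsilyloxy)methyl]-7-methoxy-2,3-dihydro-1-benzofuran-5-carbaldehyde
Product: 22 (1S,2R)-1-DHB-2-[(tert-butyldiphenylsilyloxy)methyl]but-3-yn-1-ol (anti), via allenylzinc 21 (not isolated)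
Conditions: Pd(OAc)2 (5 mol %), PPh3 (5 mol %), Et2Zn (3 equiv), THF, −78 to −20 °C; aq NH4Cl
Reagents that add atoms: none
Why: Marshall propargylation: zerovalent palladium displaces the mesylate in an anti SN2′ sense, transmetalation gives the (P)-allenylzinc, and its cyclic SE2′ addition to the aldehyde gives the anti homopropargylic alcohol, with C3 formed by net inversion of the mesylate centre and C2 (S) fixed by the closed transition state.

Step 16
Reactants: 22 (1S,2R)-1-DHB-2-[(tert-butyldiphenylsilyloxy)methyl]but-3-yn-1-ol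
Product: 23 (1S,2R)-1-DHB-2-[(tert-butyldiphenylsilyloxy)methyl]-1-(triethylsilyloxy)but-3-yne
Conditions: Et3SiOTf, 2,6-lutidine, CH2Cl2, −78 °C
Reagents that add atoms: triethylsilyl trifluoromethanesulfonate, CC[Si](CC)(CC)OS(=O)(=O)C(F)(F)F
Why: Silylation with the triflate caps the hindered benzylic alcohol, which prevents O-alkylation in the next step and later enlarges the branch that steers the epoxidation.

Step 17
Reactants: 23 (1S,2R)-1-DHB-2-[(tert-butyldiphenylsilyloxy)methyl]-1-(triethylsilyloxy)but-3-yne; 5 4-(benzyloxy)-3-methoxybenzyl bromide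
Product: 25 (1S,2R)-5-ArV-1-DHB-2-[(tert-butyldiphenylsilyloxy)methyl]-1-(triethylsilyloxy)pent-3-yne, via lithium acetylide 24 (not isolated)
Conditions: n-BuLi (1.0 equiv), THF, −78 °C; CuI (20 mol %), then 5, THF–DMPU, −78 °C to rt
Reagents that add atoms: none
Why: Copper-catalysed alkylation of a metal acetylide with a benzylic bromide forms the sp–sp3 bond through a transient copper acetylide, and one equivalent of base avoids isomerising the skipped arylalkyne.

Step 18
Reactants: 25 (1S,2R)-5-ArV-1-DHB-2-[(tert-butyldiphenylsilyloxy)methyl]-1-(triethylsilyloxy)pent-3-yne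
Product: 26 (1S,2R,3Z)-5-ArV-1-DHB-2-[(tert-butyldiphenylsilyloxy)methyl]-1-(triethylsilyloxy)pent-3-ene
Conditions: H2 (1 atm), Pd/CaCO3 poisoned with Pb(OAc)2, quinoline, EtOAc, rt
Reagents that add atoms: none
Why: Lindlar semihydrogenation adds hydrogen syn to the alkyne and stops at the (Z)-alkene, while the poisoned catalyst leaves the benzyl ethers alone.

Step 19
Reactants: 26 (1S,2R,3Z)-5-ArV-1-DHB-2-[(tert-butyldiphenylsilyloxy)methyl]-1-(triethylsilyloxy)pent-3-ene
Product: 27 (1S,2S)-2-[(2S,3R)-3-(ArV-methyl)oxiran-2-yl]-1-DHB-3-(tert-butyldiphenylsilyloxy)-1-(triethylsilyloxy)propane (cis-epoxide; C4 S, C5 R)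
Conditions: m-CPBA, NaHCO3, CH2Cl2, 0 °C
Reagents that add atoms: 3-chloroperbenzoic acid, OOC(=O)c1cccc(Cl)c1
Why: Prilezhaev epoxidation is syn-stereospecific, and in the (Z)-alkene allylic 1,3-strain holds the C3–H in the alkene plane so that the peracid adds to the face opposite the bulky CH(OSiEt3)Ar branch, which sets C4 (S) and C5 (R) from C3.

Step 20
Reactants: 27 (1S,2S)-2-[(2S,3R)-3-(ArV-methyl)oxiran-2-yl]-1-DHB-3-(tert-butyldiphenylsilyloxy)-1-(triethylsilyloxy)propane
Product: 28 (1S,2R)-2-[(2S,3R)-3-(ArV-methyl)oxiran-2-yl]-1-DHB-3-(tert-butyldiphenylsilyloxy)propan-1-ol (anti cis-4,5-epoxy alcohol; C2 S, C3 R, C4 S, C5 R)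
Conditions: HF·pyridine, pyridine, THF, 0 °C
Reagents that add atoms: none
Why: Buffered HF desilylation removes the triethylsilyl ether far faster than the two tert-butyldiphenylsilyl ethers and does not open a dialkyl epoxide at 0 °C; no centre is touched (the C3 descriptor changes by priority only).

Step 21
Reactants: 28 (1S,2R)-2-[(2S,3R)-3-(ArV-methyl)oxiran-2-yl]-1-DHB-3-(tert-butyldiphenylsilyloxy)propan-1-ol
Product: 29 (2S,3S,4S,5S)-5-(ArV-methyl)-2-DHB-3-[(tert-butyldiphenylsilyloxy)methyl]oxolan-4-ol (aryl on C2)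
Conditions: (±)-10-camphorsulfonic acid (10 mol %), CH2Cl2, 0 °C
Reagents that add atoms: none
Why: The sulfonic acid activates the oxirane oxygen by protonation and the C2 hydroxyl attacks C5 from the rear of the C5–O bond in an SN2-like intramolecular epoxide opening; loss of the proton gives the tetrahydrofuran and the free C4 hydroxyl. The closest established reaction type is the acid-catalysed cyclisation of 3,4-epoxy alcohols to tetrahydrofuran-3-ols. The single ring closes in a 5-endo-tet mode, which epoxides tolerate because the breaking C5–O bond points out of the forming five-membered ring and the strained oxirane lets the nucleophile reach a near-collinear trajectory. C5 is set by inversion of the (5R) oxirane carbon to (5S), which places the benzyl group cis to the untouched (4S) hydroxyl, while C2 and C3 are carried through unchanged. The step needs attack at C5 rather than C4 and an SN2-like rather than ionised course: attack at C4 would give a strained oxetane and is hindered by the branched C3, and neither oxirane carbon is benzylic, so no cation competes. Catalytic acid at 0 °C in a non-nucleophilic solvent should leave the benzylic C2 alcohol, the cis-dihydrobenzofuran and the silyl ethers intact.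

Step 22
Reactants: 29 (2S,3S,4S,5S)-5-(ArV-methyl)-2-DHB-3-[(tert-butyldiphenylsilyloxy)methyl]oxolan-4-ol
Product: 30 (2S,3S,4S,5S)-5-[4-(benzyloxy)-3-methoxybenzyl]-2-{(2R,3R)-2-[4-(benzyloxy)-3-methoxyphenyl]-3-(hydroxymethyl)-7-methoxy-2,3-dihydro-1-benzofuran-5-yl}-3-(hydroxymethyl)oxolan-4-ol
Conditions: TBAF, THF, rt; aq NH4Cl
Reagents that add atoms: none
Why: Fluoride-mediated desilylation cleaves both primary silyl ethers, and because the phenols are still benzylated no quinone-methide opening of the cis-dihydrobenzofuran can occur under the basic conditions.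

Step 23
Reactants: 30 (2S,3S,4S,5S)-5-[4-(benzyloxy)-3-methoxybenzyl]-2-{(2R,3R)-2-[4-(benzyloxy)-3-methoxyphenyl]-3-(hydroxymethyl)-7-methoxy-2,3-dihydro-1-benzofuran-5-yl}-3-(hydroxymethyl)oxolan-4-ol
Product: 31 (2S,3S,4S,5S)-5-(4-hydroxy-3-methoxybenzyl)-2-[(2R,3R)-2-(4-hydroxy-3-methoxyphenyl)-3-(hydroxymethyl)-7-methoxy-2,3-dihydro-1-benzofuran-5-yl]-3-(hydroxymethyl)oxolan-4-ol (target, CNP0179668.1)
Conditions: H2 (1 atm), 10% Pd/C, EtOAc, rt, stopped at complete debenzylation
Reagents that add atoms: none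
Why: Catalytic hydrogenolysis cleaves the two aryl benzyl ethers much faster than the benzylic C–O bonds of the two oxygen heterocycles, so brief neutral exposure should free both phenols without ring opening or epimerisation.

Compound list
1 | (2-hydroxy-3-methoxyphenyl)acetic acid | COc1cccc(CC(=O)O)c1O | starting material
2 | methyl (2-hydroxy-3-methoxyphenyl)acetate | COC(=O)Cc1cccc(OC)c1O | intermediate
3 | methyl (5-bromo-2-hydroxy-3-methoxyphenyl)acetate | COC(=O)Cc1cc(Br)cc(OC)c1O | intermediate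
4 | 4-(benzyloxy)-3-methoxybenzyl alcohol | COc1cc(CO)ccc1OCc1ccccc1 | starting material
5 | 4-(benzyloxy)-3-methoxybenzyl bromide | COc1cc(CBr)ccc1OCc1ccccc1 | intermediate
6 | methyl {2-[(4-benzyloxy-3-methoxybenzyl)oxy]-5-bromo-3-methoxyphenyl}acetate | COC(=O)Cc1cc(Br)cc(OC)c1OCc1ccc(OCc2ccccc2)c(OC)c1 | intermediate
7 | methyl 2-diazo-2-{2-[(4-benzyloxy-3-methoxybenzyl)oxy]-5-bromo-3-methoxyphenyl}acetate | COC(=O)C(=[N+]=[N-])c1cc(Br)cc(OC)c1OCc1ccc(OCc2ccccc2)c(OC)c1 | intermediate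
8 | methyl (2R,3S)-2-[4-(benzyloxy)-3-methoxyphenyl]-5-bromo-7-methoxy-2,3-dihydro-1-benzofuran-3-carboxylate (cis) | Brc1cc(OC)c2c(c1)[C@H](C(=O)OC)[C@H](c1ccc(OCc3ccccc3)c(OC)c1)O2 | intermediate
9 | [(2R,3R)-2-[4-(benzyloxy)-3-methoxyphenyl]-5-bromo-7-methoxy-2,3-dihydro-1-benzofuran-3-yl]methanol (cis) | Brc1cc(OC)c2c(c1)[C@H](CO)[C@H](c1ccc(OCc3ccccc3)c(OC)c1)O2 | intermediate
10 | (2R,3R)-2-[4-(benzyloxy)-3-methoxyphenyl]-5-bromo-3-[(tert-butyldiphenylsilyloxy)methyl]-7-methoxy-2,3-dihydro-1-benzofuran | Brc1cc(OC)c2c(c1)[C@H](CO[Si](c1ccccc1)(c1ccccc1)C(C)(C)C)[C@H](c1ccc(OCc3ccccc3)c(OC)c1)O2 | intermediate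
11 | aryllithium from 10 (lithium in place of bromine) | [Li]c1cc(OC)c2c(c1)[C@H](CO[Si](c1ccccc1)(c1ccccc1)C(C)(C)C)[C@H](c1ccc(OCc3ccccc3)c(OC)c1)O2 | intermediate
12 | (2R,3R)-2-[4-(benzyloxy)-3-methoxyphenyl]-3-[(tert-butyldiphenylsilyloxy)methyl]-7-methoxy-2,3-dihydro-1-benzofuran-5-carbaldehyde | O=Cc1cc(OC)c2c(c1)[C@H](CO[Si](c1ccccc1)(c1ccccc1)C(C)(C)C)[C@H](c1ccc(OCc3ccccc3)c(OC)c1)O2 | intermediate
13 | (tert-butyldiphenylsilyloxy)acetaldehyde | O=CCO[Si](c1ccccc1)(c1ccccc1)C(C)(C)C | starting material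
14 | ethynyltrimethylsilane | C#C[Si](C)(C)C | starting material
15 | lithium (trimethylsilyl)acetylide | [Li]C#C[Si](C)(C)C | intermediate
16 | rac-1-(tert-butyldiphenylsilyloxy)-4-(trimethylsilyl)but-3-yn-2-ol | C[Si](C)(C)C#CC(O)CO[Si](c1ccccc1)(c1ccccc1)C(C)(C)C | intermediate
17 | 1-(tert-butyldiphenylsilyloxy)-4-(trimethylsilyl)but-3-yn-2-one | C[Si](C)(C)C#CC(=O)CO[Si](c1ccccc1)(c1ccccc1)C(C)(C)C | intermediate
18 | (S)-1-(tert-butyldiphenylsilyloxy)-4-(trimethylsilyl)but-3-yn-2-ol | C[Si](C)(C)C#C[C@H](O)CO[Si](c1ccccc1)(c1ccccc1)C(C)(C)C | intermediate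
19 | (S)-1-(tert-butyldiphenylsilyloxy)but-3-yn-2-ol | C#C[C@H](O)CO[Si](c1ccccc1)(c1ccccc1)C(C)(C)C | intermediate
20 | (S)-1-(tert-butyldiphenylsilyloxy)but-3-yn-2-yl methanesulfonate | C#C[C@H](OS(C)(=O)=O)CO[Si](c1ccccc1)(c1ccccc1)C(C)(C)C | intermediate
21 | ethyl[(P)-4-(tert-butyldiphenylsilyloxy)buta-1,2-dien-1-yl]zinc (axial chirality on the central allene carbon) | [H]C([Zn]CC)=[C@]=C([H])CO[Si](c1ccccc1)(c1ccccc1)C(C)(C)C | intermediate
22 | (1S,2R)-1-DHB-2-[(tert-butyldiphenylsilyloxy)methyl]but-3-yn-1-ol (anti; C2 S, C3 R) | C#C[C@H](CO[Si](c1ccccc1)(c1ccccc1)C(C)(C)C)[C@H](O)c1cc(OC)c2c(c1)[C@H](CO[Si](c1ccccc1)(c1ccccc1)C(C)(C)C)[C@H](c1ccc(OCc3ccccc3)c(OC)c1)O2 | intermediate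
23 | triethylsilyl ether of 22 | C#C[C@H](CO[Si](c1ccccc1)(c1ccccc1)C(C)(C)C)[C@H](O[Si](CC)(CC)CC)c1cc(OC)c2c(c1)[C@H](CO[Si](c1ccccc1)(c1ccccc1)C(C)(C)C)[C@H](c1ccc(OCc3ccccc3)c(OC)c1)O2 | intermediate
24 | lithium acetylide of 23 | [Li]C#C[C@H](CO[Si](c1ccccc1)(c1ccccc1)C(C)(C)C)[C@H](O[Si](CC)(CC)CC)c1cc(OC)c2c(c1)[C@H](CO[Si](c1ccccc1)(c1ccccc1)C(C)(C)C)[C@H](c1ccc(OCc3ccccc3)c(OC)c1)O2 | intermediate
25 | (1S,2R)-5-ArV-1-DHB-2-[(tert-butyldiphenylsilyloxy)methyl]-1-(triethylsilyloxy)pent-3-yne | COc1cc(CC#C[C@H](CO[Si](c2ccccc2)(c2ccccc2)C(C)(C)C)[C@H](O[Si](CC)(CC)CC)c2cc(OC)c3c(c2)[C@H](CO[Si](c2ccccc2)(c2ccccc2)C(C)(C)C)[C@H](c2ccc(OCc4ccccc4)c(OC)c2)O3)ccc1OCc1ccccc1 | intermediate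
26 | (1S,2R,3Z)-5-ArV-1-DHB-2-[(tert-butyldiphenylsilyloxy)methyl]-1-(triethylsilyloxy)pent-3-ene | COc1cc(C/C=C\[C@H](CO[Si](c2ccccc2)(c2ccccc2)C(C)(C)C)[C@H](O[Si](CC)(CC)CC)c2cc(OC)c3c(c2)[C@H](CO[Si](c2ccccc2)(c2ccccc2)C(C)(C)C)[C@H](c2ccc(OCc4ccccc4)c(OC)c2)O3)ccc1OCc1ccccc1 | intermediate
27 | triethylsilyl-protected cis-4,5-epoxide (C2 S, C3 S, C4 S, C5 R) | COc1cc(C[C@H]2O[C@H]2[C@H](CO[Si](c2ccccc2)(c2ccccc2)C(C)(C)C)[C@H](O[Si](CC)(CC)CC)c2cc(OC)c3c(c2)[C@H](CO[Si](c2ccccc2)(c2ccccc2)C(C)(C)C)[C@H](c2ccc(OCc4ccccc4)c(OC)c2)O3)ccc1OCc1ccccc1 | intermediate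
28 | anti cis-4,5-epoxy alcohol with free C2 hydroxyl (C2 S, C3 R, C4 S, C5 R); precursor of the key step | COc1cc(C[C@H]2O[C@H]2[C@H](CO[Si](c2ccccc2)(c2ccccc2)C(C)(C)C)[C@H](O)c2cc(OC)c3c(c2)[C@H](CO[Si](c2ccccc2)(c2ccccc2)C(C)(C)C)[C@H](c2ccc(OCc4ccccc4)c(OC)c2)O3)ccc1OCc1ccccc1 | intermediate
29 | protected tetrahydrofuran with free C4 hydroxyl (2S,3S,4S,5S); product of the key step | COc1cc(C[C@@H]2O[C@H](c3cc(OC)c4c(c3)[C@H](CO[Si](c3ccccc3)(c3ccccc3)C(C)(C)C)[C@H](c3ccc(OCc5ccccc5)c(OC)c3)O4)[C@@H](CO[Si](c3ccccc3)(c3ccccc3)C(C)(C)C)[C@@H]2O)ccc1OCc1ccccc1 | intermediate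
30 | bis(benzyl ether) of the target (both CH2OH and the C4 hydroxyl free) | COc1cc(C[C@@H]2O[C@H](c3cc(OC)c4c(c3)[C@H](CO)[C@H](c3ccc(OCc5ccccc5)c(OC)c3)O4)[C@@H](CO)[C@@H]2O)ccc1OCc1ccccc1 | intermediate
31 | CNP0179668.1 | COc1cc(C[C@@H]2O[C@H](c3cc(OC)c4c(c3)[C@H](CO)[C@H](c3ccc(O)c(OC)c3)O4)[C@@H](CO)[C@@H]2O)ccc1O | target

Total step count: 23. Longest linear sequence: 17 steps (steps 1, 2, 4–9 and 15–23).

Steps most likely to fail

1. Step 19. Facial discrimination in the peracid epoxidation rests on allylic strain alone and may be incomplete, and the electron-rich arenes may be oxidised. The fallback sets out from alkene 26 and returns at epoxide 27. Syn-dihydroxylation with OsO4 (cat.) and NMO uses a bulkier oxidant that follows the same allylic-strain model more strictly and can be reinforced by a matched cinchona ligand; it should give the 4,5-diol F1. A one-flask Kolb–Sharpless sequence then follows: MeC(OMe)3 with PPTS gives the cyclic orthoacetate F2, AcBr opens it to the bromo acetate F3, and K2CO3 in MeOH closes the oxirane. The two inversions occur at the same carbon, so the diol configuration is retained and the cis-epoxide 27 results whichever carbon the bromide attacks.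

2. Step 21. Acid may trigger ionisation at the electron-rich benzylic sites (the C2 carbinol, the aryl–O bond of the cis-dihydrobenzofuran), or 4-exo closure may compete with the 5-endo opening. The fallback sets out from alkene 26, passes through diol F1 made as above, and returns at 29. It replaces the acid-activated epoxide by a cyclic sulfate that is opened under base. 1,1′-Sulfonyldiimidazole and NaH convert the diol directly into the cyclic sulfate F4, which avoids a ruthenium oxidation that the arenes would not tolerate. Buffered HF·pyridine removes the triethylsilyl group to give the hydroxy cyclic sulfate F5. NaH in THF then lets the C2 alkoxide displace the sulfate oxygen at C5 with inversion, which forms the five-membered ring as the tetrahydrofuran hydrogen sulfate F6. Brief hydrolysis (H2SO4 cat., H2O, THF) gives 29.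

3. Step 17. The sp–sp3 coupling may be slow enough for the benzylic bromide to decompose, or base may isomerise the skipped arylalkyne to an allene. The fallback sets out from alkyne 23 and returns at alkene 26, making the bond by sp2–sp3 coupling after the alkene geometry is fixed. NIS with AgNO3 (cat.) gives the iodoalkyne F7. Diimide reduction (2-nitrobenzenesulfonyl hydrazide, Et3N) gives the (Z)-vinyl iodide F8. Negishi coupling with the benzylzinc bromide F9 (from 5 and zinc dust) under Pd(PPh3)4 proceeds with retention of the alkene geometry and gives 26, so step 18 is no longer needed.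

Further compounds
F1 | step 19 | (4S,5R)-4,5-diol from alkene 26 (C2 triethylsilyl ether kept) | COc1cc(C[C@@H](O)[C@@H](O)[C@H](CO[Si](c2ccccc2)(c2ccccc2)C(C)(C)C)[C@H](O[Si](CC)(CC)CC)c2cc(OC)c3c(c2)[C@H](CO[Si](c2ccccc2)(c2ccccc2)C(C)(C)C)[C@H](c2ccc(OCc4ccccc4)c(OC)c2)O3)ccc1OCc1ccccc1
F2 | step 19 | cyclic orthoacetate (2-methoxy-2-methyl-1,3-dioxolane) of F1, mixture at the orthoester carbon | COc1cc(C[C@H]2OC(C)(OC)O[C@H]2[C@H](CO[Si](c2ccccc2)(c2ccccc2)C(C)(C)C)[C@H](O[Si](CC)(CC)CC)c2cc(OC)c3c(c2)[C@H](CO[Si](c2ccccc2)(c2ccccc2)C(C)(C)C)[C@H](c2ccc(OCc4ccccc4)c(OC)c2)O3)ccc1OCc1ccccc1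
F3 | step 19 | (5S)-5-bromo (4S)-4-acetate from F2 (bromide inverted at C5) | COc1cc(C[C@H](Br)[C@@H](OC(C)=O)[C@H](CO[Si](c2ccccc2)(c2ccccc2)C(C)(C)C)[C@H](O[Si](CC)(CC)CC)c2cc(OC)c3c(c2)[C@H](CO[Si](c2ccccc2)(c2ccccc2)C(C)(C)C)[C@H](c2ccc(OCc4ccccc4)c(OC)c2)O3)ccc1OCc1ccccc1
F4 | step 21 | (4S,5R)-4,5-cyclic sulfate of F1 | COc1cc(C[C@H]2OS(=O)(=O)O[C@H]2[C@H](CO[Si](c2ccccc2)(c2ccccc2)C(C)(C)C)[C@H](O[Si](CC)(CC)CC)c2cc(OC)c3c(c2)[C@H](CO[Si](c2ccccc2)(c2ccccc2)C(C)(C)C)[C@H](c2ccc(OCc4ccccc4)c(OC)c2)O3)ccc1OCc1ccccc1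
F5 | step 21 | cyclic sulfate with free C2 hydroxyl | COc1cc(C[C@H]2OS(=O)(=O)O[C@H]2[C@H](CO[Si](c2ccccc2)(c2ccccc2)C(C)(C)C)[C@H](O)c2cc(OC)c3c(c2)[C@H](CO[Si](c2ccccc2)(c2ccccc2)C(C)(C)C)[C@H](c2ccc(OCc4ccccc4)c(OC)c2)O3)ccc1OCc1ccccc1
F6 | step 21 | C4 hydrogen sulfate of tetrahydrofuran 29 | COc1cc(C[C@@H]2O[C@H](c3cc(OC)c4c(c3)[C@H](CO[Si](c3ccccc3)(c3ccccc3)C(C)(C)C)[C@H](c3ccc(OCc5ccccc5)c(OC)c3)O4)[C@@H](CO[Si](c3ccccc3)(c3ccccc3)C(C)(C)C)[C@@H]2OS(=O)(=O)O)ccc1OCc1ccccc1
F7 | step 17 | 1-iodoalkyne from 23 | IC#C[C@H](CO[Si](c1ccccc1)(c1ccccc1)C(C)(C)C)[C@H](O[Si](CC)(CC)CC)c1cc(OC)c2c(c1)[C@H](CO[Si](c1ccccc1)(c1ccccc1)C(C)(C)C)[C@H](c1ccc(OCc3ccccc3)c(OC)c1)O2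
F8 | step 17 | (Z)-vinyl iodide from F7 | I/C=C\[C@H](CO[Si](c1ccccc1)(c1ccccc1)C(C)(C)C)[C@H](O[Si](CC)(CC)CC)c1cc(OC)c2c(c1)[C@H](CO[Si](c1ccccc1)(c1ccccc1)C(C)(C)C)[C@H](c1ccc(OCc3ccccc3)c(OC)c1)O2
F9 | step 17 | [4-(benzyloxy)-3-methoxybenzyl]zinc bromide | COc1cc(C[Zn]Br)ccc1OCc1ccccc1
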